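A direct plan would make ring B as the α-chloroketone A1, join it by ether formation to the doubly acetoxymethyl-protected 2,4,6-trihydroxybenzaldehyde A2, and close ring C last by an enantioselective carbene-catalysed crossed benzoin reaction of the keto-aldehyde A3 (C3–C4 bond) to the protected ketol A4, which would then be unmasked.
Its first weak point would be the prenyl group: allylation, ring bromination and olefin cross-metathesis would spend three steps on one C5 substituent and add nothing that a single prenylation would not give.
Its second would be the benzoin ring closure, on which both ring C and the only stereocenter would hang: the acceptor would be a deactivated, ortho-substituted 2,4-dimethoxyaryl ketone, the facial selectivity would rest on the catalyst alone and would have to be repaired by recrystallisation, and base-induced aldol condensation of A3 to a 2-aroylbenzofuran would compete.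
Its third, and the step least welcome on precious material, would be the last one: enzymatic transesterification of two hindered aryl acetoxymethyl ethers of A4, a substrate for which a lipase offers no assurance, with formaldehyde set free next to a phloroglucinol ring.

Plan of the new route
The retrosynthesis first cuts the C3–OH bond and one C2–H bond, which turns ring C into the flat γ-pyrone of an isoflavone. It then cuts the C3–C1′ bond between ring C and ring B (cross-coupling), and last the O1–C2 and C2–C3 bonds of the pyrone (C2 from an amide acetal).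
The feature used is that C2 is an unsubstituted CH2 between O1 and C3, while C3 carries the aryl group, the hydroxyl group and the C4 ketone. Ring C is therefore an isoflavone pyrone plus hydride at C2 and an electrophilic oxygen at C3; hydride can enter only at C2, and the enolate so formed can react only at C3.
Ring C arises first, as an aromatic ring on ring A; ring B is joined second; ring C is dearomatised last, and that step sets the only stereocenter with an oxygen-transfer reagent that ignores the prenyl alkene.
The weak steps do not arise: no acyl-anion ring closure is needed, the prenyl group enters in one step by metalation of an aryl bromide that is already in place, and the phenols travel as silyl ethers that buffered fluoride removes.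
Key step: step 5

Assumption: the sense of induction of camphor-derived N-sulfonyloxaziridines toward tetrasubstituted cyclic enolates depends on the 8,8-substituents, so the enantiomer of the reagent that gives the (3R)-ketol is the one to use (written below as the reagent from (1S)-10-camphorsulfonic acid; its mirror image from the (1R)-acid would be used otherwise, with no other change).

Step 1
Reactants: 1 1-bromo-2,4-dimethoxybenzene; 2 1-bromo-3-methylbut-2-ene (prenyl bromide)
Product: 4 1-bromo-2,4-dimethoxy-3-(3-methylbut-2-en-1-yl)benzene, via aryllithium 3 (not isolated)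
Conditions: LiN(i-Pr)2 (1.1 equiv), THF, −78 °C, 1 h; CuBr·SMe2 (10 mol %), then 2 (1.3 equiv), −78 → 0 °C
Reagents that add atoms: 1-bromo-3-methylbut-2-ene 2, CC(C)=CCBr
Why: Directed ortho-metalation followed by copper-catalysed SN2 allylic substitution, in which the hindered amide base removes the hydrogen flanked by both methoxy groups without attacking the C–Br bond, the lithium stays at this most stabilised site, and the monovalent copper catalyst steers the aryl group to the unsubstituted CH2 terminus of prenyl bromide, so that the bromide carrying the complete ring B should form in one operation.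

Step 2
Reactants: 5 1-(2,4,6-trihydroxyphenyl)ethan-1-one
Product: 6 1-[2-hydroxy-4,6-bis(triisopropylsilyloxy)phenyl]ethan-1-one
Conditions: i-Pr3SiCl (2.2 equiv), imidazole (5 equiv), DMF, 0 → 25 °C, 16 h
Reagents that add atoms: chlorotriisopropylsilane, CC(C)[Si](Cl)(C(C)C)C(C)C
Why: Selective silylation of phenols, in which the 4-OH and one of the two equivalent ortho OH groups react while the last OH stays locked in its hydrogen bond to the acetyl group, and triisopropylsilyl ethers are chosen because they should withstand amines, arylzinc reagents and borohydrides yet fall to fluoride at the end.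

Step 3
Reactants: 6 1-[2-hydroxy-4,6-bis(triisopropylsilyloxy)phenyl]ethan-1-one; 7 N,N-dimethylformamide dimethyl acetal
Product: 9 3-iodo-5,7-bis(triisopropylsilyloxy)-4H-chromen-4-one, via enaminone 8 (not isolated)
Conditions: 7 (2.5 equiv), toluene, 80 °C, 3 h; evaporate; I2 (2.0 equiv), pyridine (2.0 equiv), CHCl3, 25 °C, 12 h
Reagents that add atoms: N,N-dimethylformamide dimethyl acetal 7, COC(OC)N(C)C; iodine, II
Why: Enaminone condensation followed by iodocyclisation (3-iodochromone synthesis from a 2-hydroxyaryl enaminone), in which the amide acetal converts the acetyl group into a vinylogous amide, iodine attacks its nucleophilic α-carbon, and the free phenol adds to the iminium carbon and expels dimethylamine, so that ring C closes through the O1–C2 bond as an aromatic γ-pyrone with iodine placed at C3.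

Step 4
Reactants: 4 1-bromo-2,4-dimethoxy-3-(3-methylbut-2-en-1-yl)benzene; 9 3-iodo-5,7-bis(triisopropylsilyloxy)-4H-chromen-4-one
Product: 12 3-[2,4-dimethoxy-3-(3-methylbut-2-en-1-yl)phenyl]-5,7-bis(triisopropylsilyloxy)-4H-chromen-4-one, via aryllithium 10 (not isolated), via arylzinc chloride 11 (not isolated)
Conditions: 4 (1.3 equiv), n-BuLi (1.3 equiv), THF, −78 °C, 20 min; ZnCl2 (1.4 equiv), −78 → 25 °C; 9 (1.0 equiv), Pd(PPh3)4 (5 mol %), THF, 50 °C, 6 h
Reagents that add atoms: none
Why: Negishi cross-coupling, in which bromine–lithium exchange at −78 °C outruns deprotonation of the benzylic-allylic CH2 group, transmetalation to zinc gives an aryl nucleophile that does not add to the chromone, and zerovalent palladium inserts into the C3–I bond of the electron-poor iodochromone, so that ring B should be joined to C3 under conditions that leave the prenyl alkene and the silyl ethers alone.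

Step 5
Reactants: 12 3-[2,4-dimethoxy-3-(3-methylbut-2-en-1-yl)phenyl]-5,7-bis(triisopropylsilyloxy)-4H-chromen-4-one
Product: 14 (3R)-3-hydroxy-3-[2,4-dimethoxy-3-(3-methylbut-2-en-1-yl)phenyl]-5,7-bis(triisopropylsilyloxy)chroman-4-one, via sodium enolate 13 (not isolated)
Conditions: NaBH(s-Bu)3 (1.1 equiv), THF, −78 °C, 1 h; [(8,8-dimethoxycamphoryl)sulfonyl]oxaziridine (1.5 equiv) in THF, −78 → −40 °C, 3 h; sat. aq. NH4Cl, −40 °C
Reagents that add atoms: [(8,8-dimethoxycamphoryl)sulfonyl]oxaziridine from (1S)-10-camphorsulfonic acid, CC1(C)[C@@H]2CC[C@]13CS(=O)(=O)N4O[C@@]34C2(OC)OC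
Why: Conjugate (1,4) hydride reduction followed by Davis asymmetric enolate hydroxylation, a reductive α-hydroxylation that dearomatises the γ-pyrone: the bulky trialkylborohydride adds hydride to C2, the unsubstituted β-carbon of the vinylogous ester, which leaves the single tetrasubstituted sodium enolate 13 of ring-fixed geometry, and this enolate attacks the electrophilic oxygen of the N-sulfonyloxaziridine through C3, after which the hemiaminal collapses to the alkoxide of 14 and the sulfonimine. The closest known reactions are the one-pot conjugate reduction–enolate oxidation of enones and the hydroxylation of 2-substituted 1-tetralone and 3-substituted chroman-4-one enolates with (camphorylsulfonyl)oxaziridines. No ring is closed, since ring C is already present as the flat pyrone and is only converted into the saturated ring of the target. The new stereocenter C3 is set under reagent control, the camphor skeleton and its 8,8-dimethoxy group leaving one face of the planar, achiral enolate open to oxygen transfer, so that the result does not depend on any earlier stereochemistry. The step needs 1,4- over 1,2-hydride addition, secured by the free C2–H position and by the peri silyloxy group that shields C4, and oxidation of the enolate alone, secured by the low temperature at which the oxaziridine does not touch the prenyl alkene or the aryl ethers and its hindered sulfonimine does not add to the enolate.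

Step 6
Reactants: 14 (3R)-3-hydroxy-3-[2,4-dimethoxy-3-(3-methylbut-2-en-1-yl)phenyl]-5,7-bis(triisopropylsilyloxy)chroman-4-one
Product: 15 (3R)-3,5,7-trihydroxy-3-[2,4-dimethoxy-3-(3-methylbut-2-en-1-yl)phenyl]chroman-4-one (CNP0269650.1)
Conditions: Bu4NF (2.4 equiv), AcOH (2.6 equiv), THF, 0 °C, 1 h; pH 7 phosphate buffer
Reagents that add atoms: none
Why: Fluoride-induced cleavage of aryl silyl ethers, in which buffered fluoride attacks silicon and the acetic acid protonates the two phenoxides at once, so that the tertiary α-ketol should meet neither the acid that would dehydrate it to the isoflavone nor a strong base, and C3, which bears no hydrogen, cannot epimerise.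

Compound list
1 | 1-bromo-2,4-dimethoxybenzene | COc1ccc(Br)c(OC)c1 | starting material
2 | 1-bromo-3-methylbut-2-ene (prenyl bromide) | CC(C)=CCBr | starting material
3 | (3-bromo-2,6-dimethoxyphenyl)lithium (not isolated) | COc1ccc(Br)c(OC)c1[Li] | intermediate
4 | 1-bromo-2,4-dimethoxy-3-(3-methylbut-2-en-1-yl)benzene | COc1ccc(Br)c(OC)c1CC=C(C)C | intermediate
5 | 1-(2,4,6-trihydroxyphenyl)ethan-1-one | CC(=O)c1c(O)cc(O)cc1O | starting material
6 | 1-[2-hydroxy-4,6-bis(triisopropylsilyloxy)phenyl]ethan-1-one | CC(=O)c1c(O)cc(O[Si](C(C)C)(C(C)C)C(C)C)cc1O[Si](C(C)C)(C(C)C)C(C)C | intermediate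
7 | N,N-dimethylformamide dimethyl acetal | COC(OC)N(C)C | starting material
8 | (E)-3-(dimethylamino)-1-[2-hydroxy-4,6-bis(triisopropylsilyloxy)phenyl]prop-2-en-1-one (not isolated) | CN(C)/C=C/C(=O)c1c(O)cc(O[Si](C(C)C)(C(C)C)C(C)C)cc1O[Si](C(C)C)(C(C)C)C(C)C | intermediate
9 | 3-iodo-5,7-bis(triisopropylsilyloxy)-4H-chromen-4-one | O=c1c(I)coc2cc(O[Si](C(C)C)(C(C)C)C(C)C)cc(O[Si](C(C)C)(C(C)C)C(C)C)c12 | intermediate
10 | [2,4-dimethoxy-3-(3-methylbut-2-en-1-yl)phenyl]lithium (not isolated) | COc1ccc([Li])c(OC)c1CC=C(C)C | intermediate
11 | chloro[2,4-dimethoxy-3-(3-methylbut-2-en-1-yl)phenyl]zinc (not isolated) | COc1ccc([Zn]Cl)c(OC)c1CC=C(C)C | intermediate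
12 | 3-[2,4-dimethoxy-3-(3-methylbut-2-en-1-yl)phenyl]-5,7-bis(triisopropylsilyloxy)-4H-chromen-4-one | COc1ccc(-c2coc3cc(O[Si](C(C)C)(C(C)C)C(C)C)cc(O[Si](C(C)C)(C(C)C)C(C)C)c3c2=O)c(OC)c1CC=C(C)C | intermediate
13 | sodium 3-[2,4-dimethoxy-3-(3-methylbut-2-en-1-yl)phenyl]-5,7-bis(triisopropylsilyloxy)-2H-chromen-4-olate (not isolated) | COc1ccc(C2=C([O-])c3c(O[Si](C(C)C)(C(C)C)C(C)C)cc(O[Si](C(C)C)(C(C)C)C(C)C)cc3OC2)c(OC)c1CC=C(C)C.[Na+] | intermediate
14 | (3R)-3-hydroxy-3-[2,4-dimethoxy-3-(3-methylbut-2-en-1-yl)phenyl]-5,7-bis(triisopropylsilyloxy)chroman-4-one | COc1ccc([C@@]2(O)COc3cc(O[Si](C(C)C)(C(C)C)C(C)C)cc(O[Si](C(C)C)(C(C)C)C(C)C)c3C2=O)c(OC)c1CC=C(C)C | intermediate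
15 | (3R)-3,5,7-trihydroxy-3-[2,4-dimethoxy-3-(3-methylbut-2-en-1-yl)phenyl]chroman-4-one (CNP0269650.1) | COc1ccc([C@@]2(O)COc3cc(O)cc(O)c3C2=O)c(OC)c1CC=C(C)C | target

Total step count: 6. Longest linear sequence: 5 steps (5 → 6 → 9 → 12 → 14 → 15).

Steps most likely to fail

Step 5. Facial discrimination may be incomplete on a hindered enolate that is still complexed to the trialkylborane, oxygen transfer may be slow, or the peri silyl group may migrate from O5 to the enolate oxygen. The fallback sets out from 12. A Weitz–Scheffer epoxidation with cumene hydroperoxide and aqueous KOH in toluene, under a cinchona-alkaloid-derived quaternary ammonium phase-transfer catalyst of the kind known to epoxidise isoflavones enantioselectively, should give the cis-fused 2,3-epoxyisoflavanone F1, with the oxirane oxygen on the C3 face that carries the hydroxyl group of 14. Thiophenol and Et3N in THF should open it at the acetal carbon C2 with inversion to the 2-(phenylsulfanyl) ketol F2. Bu3SnH with azobisisobutyronitrile in toluene at 80 °C should then replace sulfur by hydrogen through the α-alkoxy radical. The fallback comes back to the route at 14.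

Step 4. Transmetalation of the ortho-substituted arylzinc may be slow, so that reduction of the C–I bond or homocoupling takes over. The fallback sets out from 4 and 6 and forms the C3–C1′ bond before ring C exists. Palladium-catalysed α-arylation of the ketone 6 as its phenoxide–enolate (Pd2(dba)3, XPhos, NaOt-Bu 3.2 equiv, toluene, 70 °C) should give the deoxybenzoin F3. Heating F3 with the amide acetal 7 in toluene should close the pyrone ring by condensation and loss of dimethylamine. The fallback comes back to the route at 12.

Step 1. The aryl nucleophile may attack the substituted terminus of the allylic bromide (reverse prenylation), or may act as a base and eliminate HBr from it. The fallback sets out from the aryllithium 3, made from 1 as before. Allyl bromide, which has no regiochemical choice, should give 3-allyl-1-bromo-2,4-dimethoxybenzene F4. Olefin cross-metathesis of F4 with 2-methylbut-2-ene (second-generation Grubbs catalyst RuCl2(=CHPh)(PCy3)(H2IMes), CH2Cl2, 40 °C) should exchange the CH2 terminus for the isopropylidene group. The fallback comes back to the route at 4.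

Further compounds
F1 | step 5 | cis-fused 2,3-epoxide of 12, 2,3-epoxy-3-[2,4-dimethoxy-3-(3-methylbut-2-en-1-yl)phenyl]-5,7-bis(triisopropylsilyloxy)chroman-4-one, oxirane oxygen on the C3 face of the hydroxyl group of 14 | COc1ccc([C@@]23O[C@@H]2Oc4cc(O[Si](C(C)C)(C(C)C)C(C)C)cc(O[Si](C(C)C)(C(C)C)C(C)C)c4C3=O)c(OC)c1CC=C(C)C
F2 | step 5 | 3-hydroxy-3-[2,4-dimethoxy-3-(3-methylbut-2-en-1-yl)phenyl]-2-(phenylsulfanyl)-5,7-bis(triisopropylsilyloxy)chroman-4-one, C3 as in 14, phenylsulfanyl group trans to the 3-hydroxyl group | COc1ccc([C@@]2(O)[C@@H](Sc3ccccc3)Oc3cc(O[Si](C(C)C)(C(C)C)C(C)C)cc(O[Si](C(C)C)(C(C)C)C(C)C)c3C2=O)c(OC)c1CC=C(C)C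
F3 | step 4 | 2-[2,4-dimethoxy-3-(3-methylbut-2-en-1-yl)phenyl]-1-[2-hydroxy-4,6-bis(triisopropylsilyloxy)phenyl]ethan-1-one | COc1ccc(CC(=O)c2c(O)cc(O[Si](C(C)C)(C(C)C)C(C)C)cc2O[Si](C(C)C)(C(C)C)C(C)C)c(OC)c1CC=C(C)C
F4 | step 1 | 3-allyl-1-bromo-2,4-dimethoxybenzene | COc1ccc(Br)c(OC)c1CC=C
A1 | direct plan | 2-chloro-1-[2,4-dimethoxy-3-(3-methylbut-2-en-1-yl)phenyl]ethan-1-one | COc1ccc(C(=O)CCl)c(OC)c1CC=C(C)C
A2 | direct plan | 2,4-bis(acetoxymethoxy)-6-hydroxybenzaldehyde | O=Cc1c(O)cc(OCOC(C)=O)cc1OCOC(C)=O
A3 | direct plan | 2,4-bis(acetoxymethoxy)-6-{2-[2,4-dimethoxy-3-(3-methylbut-2-en-1-yl)phenyl]-2-oxoethoxy}benzaldehyde | COc1ccc(C(=O)COc2cc(OCOC(C)=O)cc(OCOC(C)=O)c2C=O)c(OC)c1CC=C(C)C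
A4 | direct plan | (3R)-5,7-bis(acetoxymethoxy)-3-hydroxy-3-[2,4-dimethoxy-3-(3-methylbut-2-en-1-yl)phenyl]chroman-4-one | COc1ccc([C@@]2(O)COc3cc(OCOC(C)=O)cc(OCOC(C)=O)c3C2=O)c(OC)c1CC=C(C)C
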